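Between the two earlier flasks the partner differs by a factor 2.50, but the target at 8.00 h differs by a factor 1.66. So try reading the flask as a balance, and look for the crossing where supply hands over to it.

the same everywhere: starting material 33 mM (fed, over 50 min)

| charge | partner | remark | time |
|---|---|---|---|
| east | 1 equiv | run made earlier |  |
| north-east | 2.5 equiv | run made earlier |  |
| eta | 1.20 equiv |  | 15 h |
| theta | 2.00 equiv |  | 15 h |
| alpha | 3.00 equiv |  | 15 h |

| run | time / h | target / % |
|---|---|---|
| east | 0.667 | 0.1 |
| east | 2.00 | 5.8 |
| east | 4.00 | 19.5 |
| east | 5.00 | 25.5 |
| east | 8.00 | 36.7 |
| north-east | 0.667 | 0.5 |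
| north-east | 1.00 | 2.9 |
| north-east | 2.00 | 12.4 |
| north-east | 4.00 | 38.5 |
| north-east | 8.00 | 60.9 |

(scatter of a reading: 0.5 percentage points)

- the analysis behind the earlier runs scatters by 0.5 percentage points, standard deviation
- steps that have been proposed: partner -> decomposition product; partner -> second intermediate; starting material -> open intermediate; open intermediate + second intermediate <-> target; 2 second intermediate -> homo product
- percentages count the whole charge, also what has not yet gone in
- "hardly changes" means that all values lie within two and a half points (for a concentration: within two and a half percent of the largest)

* amount of target at the end, in percent of the starting material charged for eta, theta, alpha, in this order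
* how the row runs (falls all the way / rises, then falls / hardly changes / rises all the way / falls, then rises)

The balance in question is open intermediate + second intermediate ⇌ target. Let y be the target as a fraction of the charge c, and e the equivalents of partner. As a first guess, count everything charged as available:

Q = y / ((1 − y)(e − y)c): east 27.8 M⁻¹, north-east 25.0 M⁻¹

The two lie close, which is encouraging. But the east value at 4.00 h is 9.12 M⁻¹, so the quotient has been climbing, and I suspect that not all of the charge counts yet. Let a share f of both charges have become intermediates by 8.00 h, the same share in both flasks, and demand one constant for both:

f = 89.0%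

K = y / ((f − y)(ef − y)c) = 40.7 M⁻¹

This K is the balance constant, the equilibrium constant of the coupling as read from these readings. The objection is that two readings fixed two unknowns, so nothing here has been tested. It is my estimate, no more.

If the missing share shrinks first-order, about 1.59% is missing at 15 h, so I take f as whole. Then y·y − (1 + e + 0.744)y + e = 0, which gives:

48.9%, 64.5%, 75.1%

One more doubt remains: second intermediate lost to homo product appears nowhere in this balance, so I treat the row as a high estimate, rising.

The forecast says 50%, 63%, 72%, rises all the way: “Homo-coupling and reversibility blunt the gain from extra partner”. At the right end it stands below my figure.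

The flasks give 47.6%, 61.1%, 69.5%: rises all the way.

    partner → decomposition product (k = 8.10 × 10⁻⁴ h⁻¹)
    partner → second intermediate (k = 0.220 h⁻¹)
    starting material → open intermediate (k = 0.390 h⁻¹)
    open intermediate + second intermediate ⇌ target (K = 49.0 M⁻¹, k = 22.0 M⁻¹ h⁻¹)
    2 second intermediate → homo product (k = 0.440 M⁻¹ h⁻¹)

In eta, of what each step had turned over by 15 h, half the opening of starting material was done by 2.20 h, half the partner's conversion by 2.98 h and half the forward coupling by 4.16 h, and at 15 h the coupling alone, both ways together, relaxes with a half-life of 0.559 h. The end amounts give a quotient of 48.7 M⁻¹ in eta and 49.5 M⁻¹ in alpha. With 40.7 M⁻¹, the balance gave 48.9% for eta and 75.1% for alpha, against 47.6% and 69.5%. At 15 h homo product stood at 1.77 mM in eta and 12.7 mM in alpha.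

(The runs are simulated for an exercise; scatter was added.)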